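**Retrosynthetic overview**

1. The strategy rests on ring A (C4a, C5, C6, C7, C8, C8a): oxygen sits on C5, C7 and C8a in a 1,3,5 relationship, C4a carries the acyl carbon C4, and C6 and C8 carry the other two oxygens. This is the pattern of a poly-β-carbonyl chain made of two methoxyacetate-type units and one acetate-type unit, folded head to tail.
2. Late stage: on a 5,7-dihydroxy-6,8-dimethoxyflavone, O7 is methylated, the O6 methyl group is cleaved and the 3'-benzyl ether is removed. Ring C (O1–C2 bond) comes from oxidative cyclisation of a 2'-hydroxychalcone whose ring A is symmetric about the acyl group.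
3. Key disconnection C4a–C8a: ring A is formed by Claisen closure of a 2,4-dimethoxy-3,5,7-triketo ester, released by Mg(OMe)2 from a 6-(cinnamoylmethyl)-4-hydroxy-3,5-dimethoxy-2-pyrone.
4. The pyrone precursor comes from C-acylation of 4-hydroxy-3,5-dimethoxy-6-methyl-2-pyrone at its methyl group with an isovanillin-derived cinnamoyl Weinreb amide. The methylpyrone comes from methyl methoxyacetate by self-Claisen condensation, terminal acetylation and lactonisation.
5. Ring order: ring B is bought with isovanillin; the pyrone ring is made and then sacrificed; ring A is closed in step 7 and ring C in step 8.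

Key step: step 7

Assumption: the stereocentres met on the way (the methoxy-bearing carbons of the acyclic keto esters and C2 of the transient flavanone) are enolisable or are destroyed later, so these compounds are handled as mixtures of stereoisomers and tautomers; the target is achiral.

**Route**

Step 1
Reactants: 1 methyl methoxyacetate (two molecules)
Product: 2 methyl 2,4-dimethoxy-3-oxobutanoate
Conditions: NaH (0.55 equiv per ester), THF, 0 °C to reflux; then cold aq. HCl
Reagents that add atoms: none
Why: Claisen self-condensation, in which the ester enolate of one molecule acylates a second and irreversible deprotonation of the β-keto ester product pulls the equilibrium forward.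

Step 2
Reactants: 2 methyl 2,4-dimethoxy-3-oxobutanoate; 3 N-methoxy-N-methylacetamide
Product: 4 methyl 2,4-dimethoxy-3,5-dioxohexanoate
Conditions: LiN(iPr)2 (2.2 equiv), THF, −78 to 0 °C; then 3, −78 to 0 °C; aq. HCl
Reagents that add atoms: none
Why: β-Keto ester dianion acylation (Weinreb ketone synthesis), in which double deprotonation places the more reactive carbanion on the terminal methoxymethylene carbon and the chelated tetrahedral adduct collapses to the ketone only on work-up, so the reaction should stop at mono-C-acylation.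

Step 3
Reactants: 4 methyl 2,4-dimethoxy-3,5-dioxohexanoate
Product: 5 4-hydroxy-3,5-dimethoxy-6-methyl-2H-pyran-2-one
Conditions: DBU (1.1 equiv), toluene, reflux; then aq. HCl
Reagents that add atoms: none
Why: Base-mediated enol lactonisation of a 3,5-diketo ester, in which the enol oxygen of the terminal ketone attacks the ester carbonyl (6-exo-trig) and loss of methanol gives the 4-hydroxy-2-pyrone.

Step 4
Reactants: 6 isovanillin (3-hydroxy-4-methoxybenzaldehyde)
Product: 7 3-benzyloxy-4-methoxybenzaldehyde
Conditions: BnBr, K2CO3, DMF, rt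
Reagents that add atoms: benzyl bromide, BrCc1ccccc1
Why: Williamson ether synthesis on the only phenol, with a non-enolisable aldehyde that is inert to carbonate.

Step 5
Reactants: 7 3-benzyloxy-4-methoxybenzaldehyde; 8 diethyl {2-[methoxy(methyl)amino]-2-oxoethyl}phosphonate
Product: 9 (E)-3-(3-benzyloxy-4-methoxyphenyl)-N-methoxy-N-methylprop-2-enamide
Conditions: NaH, THF, 0 °C to rt
Reagents that add atoms: none
Why: Horner–Wadsworth–Emmons olefination with an amide-stabilised phosphonate, which should give the E alkene under thermodynamic control and delivers the acyl donor directly as its Weinreb amide.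

Step 6
Reactants: 5 4-hydroxy-3,5-dimethoxy-6-methyl-2H-pyran-2-one; 9 (E)-3-(3-benzyloxy-4-methoxyphenyl)-N-methoxy-N-methylprop-2-enamide
Product: 10 6-[(E)-4-(3-benzyloxy-4-methoxyphenyl)-2-oxobut-3-en-1-yl]-4-hydroxy-3,5-dimethoxy-2H-pyran-2-one
Conditions: LiN(iPr)2 (2.2 equiv), THF–DMPU, −78 to −30 °C; then 9 (0.9 equiv), −78 to 0 °C; 1 M HCl
Reagents that add atoms: none
Why: Acylation of a 4-hydroxy-6-methyl-2-pyrone O,C-dianion (Weinreb ketone synthesis), in which the exocyclic carbanion is the nucleophilic site as in triacetic acid lactone, the unsaturated Weinreb amide is attacked 1,2, and the chelated adduct keeps the acidic β-dicarbonyl product masked until work-up.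

Step 7
Reactants: 10 6-[(E)-4-(3-benzyloxy-4-methoxyphenyl)-2-oxobut-3-en-1-yl]-4-hydroxy-3,5-dimethoxy-2H-pyran-2-one
Product: 12 (E)-3-(3-benzyloxy-4-methoxyphenyl)-1-(2,4,6-trihydroxy-3,5-dimethoxyphenyl)prop-2-en-1-one, via open-chain triketo methyl ester 11 (not isolated)
Conditions: Mg(OMe)2 (8 equiv), MeOH, reflux, Ar; then cold 1 M HCl
Reagents that add atoms: none
Why: Methoxide delivered on magnesium opens the lactone of 10 at C2 to the magnesium-chelated triketo ester 11, and the carbanion of the chain methylene flanked by two ketones (future C4a) adds to the ester carbonyl (future C8a); loss of methoxide and enolisation give the aromatic acylphloroglucinol. The closest known reaction is the Mg(OMe)2-mediated conversion of 6-(2-oxoalkyl)-4-hydroxy-2-pyrones into acylphloroglucinols, an intramolecular Claisen (Dieckmann-type) condensation. Ring A closes 6-exo-trig at the ester carbonyl and forms the C4a–C8a bond. No stereocentre is created, and the E olefin takes no part and should be kept. The step needs Claisen rather than aldol folding: the only other six-membered closure, attack of the ester α-carbon on the cinnamoyl ketone, gives an adduct whose ring carbon is quaternary (methoxy and ester) and cannot dehydrate to an arene, so it should revert, while magnesium chelation of the 1,3-dicarbonyl units holds the chain in the Claisen geometry and the α-methoxy group makes the ester more electrophilic. The product ring is symmetric about the acyl group, so closure of ring C on either ortho hydroxyl leads to one flavone.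

Step 8
Reactants: 12 (E)-3-(3-benzyloxy-4-methoxyphenyl)-1-(2,4,6-trihydroxy-3,5-dimethoxyphenyl)prop-2-en-1-one
Product: 14 2-(3-benzyloxy-4-methoxyphenyl)-5,7-dihydroxy-6,8-dimethoxy-4H-chromen-4-one, via racemic flavanone 13 (not isolated)
Conditions: I2 (10 mol %), DMSO, 120 °C
Reagents that add atoms: none
Why: Iodine-catalysed oxidative cyclisation of a 2'-hydroxychalcone (6-endo oxa-Michael closure to the flavanone, α-iodination and loss of HI, with DMSO turning HI back into I2), helped by ring A having no free CH to iodinate; any flavanone already formed in step 7 converges here.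

Step 9
Reactants: 14 2-(3-benzyloxy-4-methoxyphenyl)-5,7-dihydroxy-6,8-dimethoxy-4H-chromen-4-one
Product: 15 2-(3-benzyloxy-4-methoxyphenyl)-5-hydroxy-6,7,8-trimethoxy-4H-chromen-4-one
Conditions: MeI (1.1 equiv), K2CO3 (1.2 equiv), acetone, 40 °C
Reagents that add atoms: iodomethane, CI
Why: Selective Williamson methylation, since the 7-hydroxyl is a vinylogous acid and is deprotonated first, while the 5-hydroxyl is locked in a hydrogen bond to the C4 carbonyl and should stay free with one equivalent of electrophile.

Step 10
Reactants: 15 2-(3-benzyloxy-4-methoxyphenyl)-5-hydroxy-6,7,8-trimethoxy-4H-chromen-4-one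
Product: 16 2-(3-benzyloxy-4-methoxyphenyl)-5,6-dihydroxy-7,8-dimethoxy-4H-chromen-4-one
Conditions: AlBr3 (4 equiv), MeCN, 0 °C to rt; then 1 M HCl, 50 °C
Reagents that add atoms: none
Why: Chelation-directed Lewis acid ether cleavage, in which aluminium held by the O5 phenoxide and the C4 carbonyl activates the neighbouring, out-of-plane O6 methyl ether for SN2 attack by bromide, while the 7-, 8- and 4'-methyl ethers have no adjacent aluminium phenoxide and acetonitrile tempers the Lewis acid so that the benzyl ether should survive at low temperature.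

Step 11
Reactants: 16 2-(3-benzyloxy-4-methoxyphenyl)-5,6-dihydroxy-7,8-dimethoxy-4H-chromen-4-one
Product: 17 5,6,3'-trihydroxy-7,8,4'-trimethoxyflavone (5,6-dihydroxy-2-(3-hydroxy-4-methoxyphenyl)-7,8-dimethoxy-4H-chromen-4-one)
Conditions: H2 (1 atm), 10% Pd/C, EtOAc–MeOH, rt
Reagents that add atoms: none
Why: Catalytic hydrogenolysis of the aryl benzyl ether, under which the conjugated C2=C3 bond of the flavone and the methyl ethers should be untouched and the air-sensitive 5,6-diol is kept under a reducing atmosphere.

**Compound list**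

1 | methyl methoxyacetate | COCC(=O)OC | starting material
2 | methyl 2,4-dimethoxy-3-oxobutanoate | COCC(=O)C(OC)C(=O)OC | intermediate
3 | N-methoxy-N-methylacetamide | CC(=O)N(C)OC | starting material
4 | methyl 2,4-dimethoxy-3,5-dioxohexanoate | COC(=O)C(OC)C(=O)C(OC)C(C)=O | intermediate
5 | 4-hydroxy-3,5-dimethoxy-6-methyl-2H-pyran-2-one | CC1=C(OC)C(O)=C(OC)C(=O)O1 | intermediate
6 | isovanillin (3-hydroxy-4-methoxybenzaldehyde) | COc1ccc(C=O)cc1O | starting material
7 | 3-benzyloxy-4-methoxybenzaldehyde | COc1ccc(C=O)cc1OCc1ccccc1 | intermediate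
8 | diethyl {2-[methoxy(methyl)amino]-2-oxoethyl}phosphonate | CCOP(=O)(CC(=O)N(C)OC)OCC | starting material
9 | (E)-3-(3-benzyloxy-4-methoxyphenyl)-N-methoxy-N-methylprop-2-enamide | COc1ccc(/C=C/C(=O)N(C)OC)cc1OCc1ccccc1 | intermediate
10 | 6-[(E)-4-(3-benzyloxy-4-methoxyphenyl)-2-oxobut-3-en-1-yl]-4-hydroxy-3,5-dimethoxy-2H-pyran-2-one | COc1ccc(/C=C/C(=O)CC2=C(OC)C(O)=C(OC)C(=O)O2)cc1OCc1ccccc1 | intermediate
11 | methyl (E)-9-(3-benzyloxy-4-methoxyphenyl)-2,4-dimethoxy-3,5,7-trioxonon-8-enoate (formed as its magnesium enolate, not isolated) | COC(=O)C(OC)C(=O)C(OC)C(=O)CC(=O)/C=C/c1ccc(OC)c(OCc2ccccc2)c1 | intermediate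
12 | (E)-3-(3-benzyloxy-4-methoxyphenyl)-1-(2,4,6-trihydroxy-3,5-dimethoxyphenyl)prop-2-en-1-one | COc1ccc(/C=C/C(=O)c2c(O)c(OC)c(O)c(OC)c2O)cc1OCc1ccccc1 | intermediate
13 | racemic 2-(3-benzyloxy-4-methoxyphenyl)-5,7-dihydroxy-6,8-dimethoxychroman-4-one (not isolated) | COc1ccc(C2CC(=O)c3c(O)c(OC)c(O)c(OC)c3O2)cc1OCc1ccccc1 | intermediate
14 | 2-(3-benzyloxy-4-methoxyphenyl)-5,7-dihydroxy-6,8-dimethoxy-4H-chromen-4-one | COc1ccc(-c2cc(=O)c3c(O)c(OC)c(O)c(OC)c3o2)cc1OCc1ccccc1 | intermediate
15 | 2-(3-benzyloxy-4-methoxyphenyl)-5-hydroxy-6,7,8-trimethoxy-4H-chromen-4-one | COc1ccc(-c2cc(=O)c3c(O)c(OC)c(OC)c(OC)c3o2)cc1OCc1ccccc1 | intermediate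
16 | 2-(3-benzyloxy-4-methoxyphenyl)-5,6-dihydroxy-7,8-dimethoxy-4H-chromen-4-one | COc1ccc(-c2cc(=O)c3c(O)c(O)c(OC)c(OC)c3o2)cc1OCc1ccccc1 | intermediate
17 | 5,6,3'-trihydroxy-7,8,4'-trimethoxyflavone | COc1ccc(-c2cc(=O)c3c(O)c(O)c(OC)c(OC)c3o2)cc1O | target

**Totals**

Total step count: 11. Longest linear sequence: 9 steps (steps 1, 2, 3, 6, 7, 8, 9, 10, 11, from methyl methoxyacetate); the ring B branch (steps 4 and 5) joins at step 6.

**Three steps most likely to fail, with fallbacks**

The first risk is step 7. The chain may fold in the aldol sense (ester α-carbon onto the cinnamoyl ketone) and then lose the ester carbon, or methoxide may cut the triketo chain by retro-Claisen attack, before the Claisen closure takes place. The two α-methoxy groups may also slow the enolisations that lead to the arene. The fallback for step 7 builds ring A from an aromatic precursor instead of by folding; it sets out from 7 and comes back at 15. Purchased 2,6-dimethoxy-1,4-benzoquinone F1 is submitted to Thiele–Winter acetoxylation (Ac2O, catalytic H2SO4) to give 1,2,4-triacetoxy-3,5-dimethoxybenzene F2. Deacetylation under nitrogen gives 3,5-dimethoxybenzene-1,2,4-triol F3, which is methylated in the same flask (Me2SO4, aq. NaOH) to pentamethoxybenzene F4. Friedel–Crafts acetylation (AcCl, AlCl3, Et2O), which also cleaves one ortho methyl ether through the ketone chelate, gives 2'-hydroxy-3',4',5',6'-tetramethoxyacetophenone F5. Claisen–Schmidt condensation of this ketone with 7 (KOH, EtOH, rt) gives (E)-3-(3-benzyloxy-4-methoxyphenyl)-1-(2-hydroxy-3,4,5,6-tetramethoxyphenyl)prop-2-en-1-one F6. Oxidative cyclisation (catalytic I2, DMSO, 120 °C) gives 2-(3-benzyloxy-4-methoxyphenyl)-5,6,7,8-tetramethoxy-4H-chromen-4-one F7. Selective cleavage of the peri 5-methyl ether (AlCl3, MeCN) then gives 15, from which the last two steps of the route follow unchanged.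

The second risk is step 6. Deprotonation of the pyrone may be incomplete or misdirected, because the 5-methoxy group next to the methyl changes its acidity. The carbanion or residual amide base may add in a conjugate sense to the cinnamoyl unit, and the base may strip formaldehyde from the Weinreb amide. The fallback for step 6 leaves the pyrone out of the chain-building step; it sets out from 4 and comes back at 11. Triple deprotonation of 4 (LiN(iPr)2, 3.3 equiv, THF, −78 to 0 °C) and acylation of the terminal methyl carbanion, the last formed and most reactive site, with 9 should give the open-chain triketo ester 11 directly. It is isolated after mild acid work-up as its enol mixture and then closed to 12 with Mg(OMe)2 in MeOH under the conditions of the key step. This fallback makes no compound outside the compound list, so its entry below is F0.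

The third risk is step 10. The benzyl ether may be lost under the Lewis acid, after which the aluminium 3'-phenoxide can direct cleavage of the 4'-methyl ether. Demethylation may also run on to O7 once the O6 phenoxide has formed. The fallback for step 10 replaces the chelating benzyl ether by a non-chelating, electron-withdrawing ester before the Lewis acid treatment; it sets out from 15 and comes back at 17. Hydrogenolysis of 15 (H2, Pd/C) gives 5-hydroxy-2-(3-hydroxy-4-methoxyphenyl)-6,7,8-trimethoxy-4H-chromen-4-one F8. Acylation of the only non-chelated phenol (pivaloyl chloride, Et3N, CH2Cl2, 0 °C) gives 5-(5-hydroxy-6,7,8-trimethoxy-4-oxo-4H-chromen-2-yl)-2-methoxyphenyl 2,2-dimethylpropanoate F9. The AlBr3–MeCN demethylation is then run on this ester, whose acyloxy oxygen cannot hold aluminium next to the 4'-methoxyl, and gives 5-(5,6-dihydroxy-7,8-dimethoxy-4-oxo-4H-chromen-2-yl)-2-methoxyphenyl 2,2-dimethylpropanoate F10. Methanolysis of the aryl ester (K2CO3, degassed MeOH, rt, Ar) gives 17.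

**Further compounds**

F1 | step 7 | 2,6-dimethoxy-1,4-benzoquinone | COC1=CC(=O)C=C(OC)C1=O
F2 | step 7 | 1,2,4-triacetoxy-3,5-dimethoxybenzene | COc1cc(OC(C)=O)c(OC(C)=O)c(OC)c1OC(C)=O
F3 | step 7 | 3,5-dimethoxybenzene-1,2,4-triol | COc1cc(O)c(O)c(OC)c1O
F4 | step 7 | pentamethoxybenzene | COc1cc(OC)c(OC)c(OC)c1OC
F5 | step 7 | 2'-hydroxy-3',4',5',6'-tetramethoxyacetophenone | CC(=O)c1c(O)c(OC)c(OC)c(OC)c1OC
F6 | step 7 | (E)-3-(3-benzyloxy-4-methoxyphenyl)-1-(2-hydroxy-3,4,5,6-tetramethoxyphenyl)prop-2-en-1-one | COc1ccc(/C=C/C(=O)c2c(O)c(OC)c(OC)c(OC)c2OC)cc1OCc1ccccc1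
F7 | step 7 | 2-(3-benzyloxy-4-methoxyphenyl)-5,6,7,8-tetramethoxy-4H-chromen-4-one | COc1ccc(-c2cc(=O)c3c(OC)c(OC)c(OC)c(OC)c3o2)cc1OCc1ccccc1
F0 | step 6 | none | none
F8 | step 10 | 5-hydroxy-2-(3-hydroxy-4-methoxyphenyl)-6,7,8-trimethoxy-4H-chromen-4-one | COc1ccc(-c2cc(=O)c3c(O)c(OC)c(OC)c(OC)c3o2)cc1O
F9 | step 10 | 5-(5-hydroxy-6,7,8-trimethoxy-4-oxo-4H-chromen-2-yl)-2-methoxyphenyl 2,2-dimethylpropanoate | COc1ccc(-c2cc(=O)c3c(O)c(OC)c(OC)c(OC)c3o2)cc1OC(=O)C(C)(C)C
F10 | step 10 | 5-(5,6-dihydroxy-7,8-dimethoxy-4-oxo-4H-chromen-2-yl)-2-methoxyphenyl 2,2-dimethylpropanoate | COc1ccc(-c2cc(=O)c3c(O)c(O)c(OC)c(OC)c3o2)cc1OC(=O)C(C)(C)C
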